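(Readings and results were generated by integration with made-up constants; noise was put on by code.)

In a one-step world a molecule of E has one road, and its age tells me nothing about what it became. In the beta run J reads 31% at 8.00 min and 10% at 25.0 min, while Q rises from 36% to 63%, so here age matters.

| flask | E | X | remark | time |
|---|---|---|---|---|
| beta | 10 mM | 10 mM | run made earlier |  |
| theta | 14 mM | 10 mM | run made earlier |  |
| delta | 22 mM | 10 mM | run made earlier |  |
| gamma | 10 mM | 5 mM | run made earlier |  |
| noon | 10 mM | 10.0 mM | everything together in a closed stirred flask, run for 25 min | 25 min |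
| summer | 10 mM | 10.0 mM | a single well-mixed tank run continuously and read at steady state, 25 min in it on average |  |
| dawn | 10 mM | 10.0 mM (fed, over 25.0 min) | all but X at the start; X goes in evenly over 25.0 min, the run ends at 25 min | 25 min |
| winter | 10 mM (fed, over 25.0 min) | 10.0 mM | a stirred flask in which E is dosed at a steady rate over 25.0 min without added volume, worked up at 25 min | 25 min |

| run | time / min | J / % | D / % | Q / % |
|---|---|---|---|---|
| beta | 3.00 | 26 | 11 | 5 |
| beta | 8.00 | 31 | 21 | 36 |
| beta | 15.0 | 19 | 27 | 58 |
| beta | 25.0 | 10 | 23 | 63 |
| theta | 4.00 | 31 | 15 | 13 |
| theta | 10.0 | 25 | 24 | 45 |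
| theta | 20.0 | 13 | 25 | 64 |
| theta | 30.0 | 9 | 25 | 64 |
| delta | 8.00 | 31 | 19 | 37 |
| delta | 15.0 | 18 | 25 | 59 |
| delta | 25.0 | 11 | 24 | 64 |
| delta | 30.0 | 8 | 25 | 67 |
| gamma | 4.00 | 30 | 15 | 13 |
| gamma | 10.0 | 29 | 25 | 45 |
| gamma | 20.0 | 12 | 25 | 60 |
| gamma | 30.0 | 10 | 25 | 65 |

(standard deviation of a reading: 1.5 percentage points)

- the stated concentrations are those of everything mixed, before any reaction; amounts are the same in each set-up
- the analysis behind the earlier runs scatters by 1.5 percentage points, standard deviation
- the feed brings no volume worth counting
- the earlier runs were made in a closed, stirred flask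

- the set-up with the highest share of J in all that became J or D or Q, at the outlet or at the end ("none" if the first two lie within 2 percentage points) (noon / summer / dawn / winter / none)
- share of J in all that became J or D or Q, at the outlet or at the end, noon
- share of J in all that became J or D or Q, at the outlet or at the end, summer
- share of J in all that became J or D or Q, at the outlet or at the end, dawn
- share of J in all that became J or D or Q, at the outlet or at the end, winter

A molecule of E goes to D, or to J and then on to Q. My first estimate uses the latest readings of the theta, delta and gamma runs, at 30.0 min, pooled: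

J/(J+D+Q) = 9.06%

Noon repeats the recipe of the beta run, whose reading at 25.0 min gives 10.4%. Can molecules in one flask disturb each other? Hardly, it seems. Q reads 59% in the delta run against 58% in the beta run at 15.0 min, although [E] differs, and 45% in the gamma run against 45% in the theta run at 10.0 min, with less X. So I take the steps as first order in E, with X idle, and dawn equals noon.

But winter breaks my estimate, since its molecules arrive evenly and are aged from zero to 25.0 min at the end. Winter is then one molecule's life sampled evenly. I therefore need the time-as-J share, minutes spent as J over minutes spent as any product, with straight lines through the beta readings: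

as J: 5.02 min

as product: 20.6 min

W = 24.3%

Are so few readings enough? The gap to noon, 14 percentage points, stands against a scatter of 1.5 points per reading, so I keep it. The tank's mean age, 25 min, exceeds winter's 12.5 min, so I put summer below W.

The forecast names winter: noon 11%, summer 21%, dawn 11%, winter 27%, saying “product ages run about 0–21 min”. My winter figure is lower.

    E ⇌ Z (K = 20.0, k = 0.00650 s⁻¹)
    Z → D (k = 0.00280 s⁻¹)
    Z → J (k = 0.00860 s⁻¹)
    J ⇌ Q (K = 6.40, k = 0.00340 s⁻¹)
    X ⇌ L (K = 1.50, k = 0.0120 s⁻¹)

The flask gives winter: noon 10.9%, summer 19.7%, dawn 10.9%, winter 23.3%, against my 24.3%. At its end, winter still holds E at 11% of the charge. Winter's lead belongs to that reading time. At 1.0 h its youngest dose is 35.0 min old, past the last reading at 30.0 min, so the time-as-J reckoning falls back to 9.06%. Winter read then gives 10.2%, against noon's 10.9%.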